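**Retrosynthetic overview**

1. The target is a (2R,3R)-3-hydroxychroman-4-one (rings A and C) bonded through C2 to C4 of a trans-(2R,3S)-2-aryl-3-(hydroxymethyl)-2,3-dihydrobenzofuran (rings B and D). The end game is acid unmasking followed by hydrogenolysis of four benzyl ethers.
2. Ring C is built last, in one flask, from three pieces. C2–C3 comes from an auxiliary-controlled glycolate aldol of lactone 19 with aldehyde 15. O1–C8a and C4–C4a come from insertion of benzyne 25 (ring A, from 22) between the aldolate oxygen and the lactone carbonyl.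
3. Enabling feature: in ring C the chain O1–C2–C3(OH)–C4(=O) is a β-oxy-α-hydroxy carbonyl (aldol retron at C2–C3). Its ends O1 and C4 sit on the neighbouring ring A carbons C8a and C4a, and C4a lies next to the C5 oxygen. This is the pattern left when an alkoxide adds to a 3,5-dioxygenated benzyne remote from the alkoxy group and the ortho carbanion is then acylated.
4. Ring D is formed first (step 4) by imine-directed C–H alkylation; the aldehyde that directs it is the later aldol acceptor. Order of ring formation: D, then C. Rings A, B and the guaiacyl ring are bought as arenes.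

Key step: step 15

Assumption: the (S)-1-aminoindane imine is taken to steer the rhodium-mediated hydroarylation to the alkene face that gives the (2R) centre of the benzofuran, as the mirror image of the amine/product pairing recalled for the (2S) series of this reaction type; if the sense is the opposite, the (R)-amine is needed.

**Route**

Step 1
Reactants: 1 4-(benzyloxy)-3-methoxybenzaldehyde
Product: 2 1-(benzyloxy)-4-(2,2-dibromoethenyl)-2-methoxybenzene
Conditions: CBr4, PPh3, CH2Cl2, 0 °C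
Reagents that add atoms: carbon tetrabromide, BrC(Br)(Br)Br
Why: Corey–Fuchs dibromo-olefination of an aromatic aldehyde by the ylide from CBr4 and PPh3 is general and leaves the benzyl ether untouched.

Step 2
Reactants: 2 1-(benzyloxy)-4-(2,2-dibromoethenyl)-2-methoxybenzene
Product: 4 methyl 3-[4-(benzyloxy)-3-methoxyphenyl]prop-2-ynoate, via lithium acetylide 3 (not isolated)
Conditions: n-BuLi (2.2 equiv), THF, −78 to 0 °C; then ClCO2Me, −78 °C
Reagents that add atoms: methyl chloroformate, COC(=O)Cl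
Why: Second stage of the Corey–Fuchs alkyne synthesis (bromine–lithium exchange, 1,2-shift, deprotonation) gives the lithium acetylide, which is C-acylated by the chloroformate.

Step 3
Reactants: 4 methyl 3-[4-(benzyloxy)-3-methoxyphenyl]prop-2-ynoate; 5 4-(benzyloxy)-3-hydroxybenzaldehyde
Product: 6 methyl (2Z)-3-[2-(benzyloxy)-5-formylphenoxy]-3-[4-(benzyloxy)-3-methoxyphenyl]prop-2-enoate
Conditions: Cs2CO3 (cat.), DMF, 50 °C
Reagents that add atoms: none
Why: Base-catalysed oxa-Michael addition of the phenoxide to the aryl propiolate should proceed by anti addition and give the (Z)-3-aryloxyacrylate, which is purified to a single geometric isomer.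

Step 4
Reactants: 6 methyl (2Z)-3-[2-(benzyloxy)-5-formylphenoxy]-3-[4-(benzyloxy)-3-methoxyphenyl]prop-2-enoate; 7 (S)-1-aminoindane
Product: 10 methyl (2R,3S)-7-(benzyloxy)-2-[4-(benzyloxy)-3-methoxyphenyl]-4-formyl-2,3-dihydro-1-benzofuran-3-carboxylate (2,3-cis), via N-indanyl imine 8 (not isolated), via cyclised imine 9 (not isolated)
Conditions: 4 Å molecular sieves, toluene, rt; then [RhCl(C8H14)2]2 (10 mol %), (C5H5)Fe(C5H4PCy2) (30 mol %), toluene, 75 °C; then 1 M aq. HCl, THF, rt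
Reagents that add atoms: water, O
Why: Imine-directed ortho C–H activation by monovalent rhodium and intramolecular syn hydroarylation of the tethered acrylate (5-exo closure of ring D) has close precedent on 3-aryloxyacrylates of this type; the chiral N-indanyl group selects the alkene face and so sets C2, syn addition to the (Z)-alkene places C3 cis to it, and hydrolysis returns the aldehyde.

Step 5
Reactants: 10 methyl (2R,3S)-7-(benzyloxy)-2-[4-(benzyloxy)-3-methoxyphenyl]-4-formyl-2,3-dihydro-1-benzofuran-3-carboxylate (2,3-cis)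
Product: 11 methyl (2R,3R)-7-(benzyloxy)-2-[4-(benzyloxy)-3-methoxyphenyl]-4-formyl-2,3-dihydro-1-benzofuran-3-carboxylate (2,3-trans)
Conditions: NaOMe (0.2 equiv), MeOH/THF, rt
Reagents that add atoms: none
Why: Base-mediated epimerisation of the ester α-centre C3 should give the more stable 2,3-trans isomer, while C2 carries no acidic hydrogen and keeps its configuration.

Step 6
Reactants: 11 methyl (2R,3R)-7-(benzyloxy)-2-[4-(benzyloxy)-3-methoxyphenyl]-4-formyl-2,3-dihydro-1-benzofuran-3-carboxylate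
Product: 12 methyl (2R,3R)-7-(benzyloxy)-2-[4-(benzyloxy)-3-methoxyphenyl]-4-(dimethoxymethyl)-2,3-dihydro-1-benzofuran-3-carboxylate
Conditions: HC(OMe)3, p-TsOH (cat.), MeOH, rt
Reagents that add atoms: trimethyl orthoformate, COC(OC)OC
Why: Acid-catalysed acetalisation masks the aldehyde so that the ester can be reduced alone.

Step 7
Reactants: 12 methyl (2R,3R)-7-(benzyloxy)-2-[4-(benzyloxy)-3-methoxyphenyl]-4-(dimethoxymethyl)-2,3-dihydro-1-benzofuran-3-carboxylate
Product: 13 [(2R,3S)-7-(benzyloxy)-2-[4-(benzyloxy)-3-methoxyphenyl]-4-(dimethoxymethyl)-2,3-dihydro-1-benzofuran-3-yl]methanol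
Conditions: LiAlH4, THF, 0 °C
Reagents that add atoms: none
Why: Hydride reduction of the ester to the primary alcohol fixes C3 (no longer epimerisable) and spares the acetal and benzyl ethers.

Step 8
Reactants: 13 [(2R,3S)-7-(benzyloxy)-2-[4-(benzyloxy)-3-methoxyphenyl]-4-(dimethoxymethyl)-2,3-dihydro-1-benzofuran-3-yl]methanol
Product: 14 tert-butyl{[(2R,3S)-7-(benzyloxy)-2-[4-(benzyloxy)-3-methoxyphenyl]-4-(dimethoxymethyl)-2,3-dihydro-1-benzofuran-3-yl]methoxy}dimethylsilane
Conditions: TBSCl, imidazole, DMF, rt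
Reagents that add atoms: tert-butyldimethylsilyl chloride, CC(C)(C)[Si](C)(C)Cl
Why: Standard silylation of a primary alcohol gives an ether that survives the strong bases of step 15 and falls off in the acid step 16.

Step 9
Reactants: 14 tert-butyl{[(2R,3S)-7-(benzyloxy)-2-[4-(benzyloxy)-3-methoxyphenyl]-4-(dimethoxymethyl)-2,3-dihydro-1-benzofuran-3-yl]methoxy}dimethylsilane
Product: 15 (2R,3S)-7-(benzyloxy)-2-[4-(benzyloxy)-3-methoxyphenyl]-3-({[tert-butyl(dimethyl)silyl]oxy}methyl)-2,3-dihydro-1-benzofuran-4-carbaldehyde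
Conditions: PPTS (cat.), acetone/H2O, rt
Reagents that add atoms: water, O
Why: The dimethyl acetal of an electron-rich benzaldehyde should hydrolyse under acid too weak to cleave the primary silyl ether.

Step 10
Reactants: 16 (S)-3-chloropropane-1,2-diol
Product: 17 (2S,3S,5S)-5-(chloromethyl)-2,3-dimethoxy-2,3-dimethyl-1,4-dioxane
Conditions: butane-2,3-dione, HC(OMe)3, camphorsulfonic acid (cat.), MeOH, reflux
Reagents that add atoms: butane-2,3-dione, CC(=O)C(C)=O; trimethyl orthoformate, COC(OC)OC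
Why: Acid-catalysed butane-2,3-diacetal formation is under thermodynamic control (both methoxy groups axial, chloromethyl equatorial), so the diol stereocentre fixes both new ketal centres.

Step 11
Reactants: 17 (2S,3S,5S)-5-(chloromethyl)-2,3-dimethoxy-2,3-dimethyl-1,4-dioxane
Product: 18 (2S,3S)-2,3-dimethoxy-2,3-dimethyl-5-methylidene-1,4-dioxane
Conditions: KOt-Bu, THF, 0 °C to rt
Reagents that add atoms: none
Why: E2 elimination of HCl gives the exocyclic enol ether; the ketal centres are untouched.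

Step 12
Reactants: 18 (2S,3S)-2,3-dimethoxy-2,3-dimethyl-5-methylidene-1,4-dioxane
Product: 19 (5S,6S)-5,6-dimethoxy-5,6-dimethyl-1,4-dioxan-2-one
Conditions: O3, CH2Cl2/MeOH, −78 °C; then Me2S
Reagents that add atoms: ozone, [O-][O+]=O
Why: Ozonolysis of the enol ether double bond gives the lactone, a chiral glycolic acid equivalent whose only stereocentres are the two ketal carbons.

Step 13
Reactants: 20 3,5-bis(benzyloxy)phenol
Product: 21 3,5-bis(benzyloxy)-2-iodophenol
Conditions: N-iodosuccinimide, CH2Cl2, 0 °C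
Reagents that add atoms: N-iodosuccinimide, O=C1CCC(=O)N1I
Why: Electrophilic aromatic iodination of a 3,5-dialkoxyphenol should prefer the position ortho to OH and para to one benzyloxy group over the site flanked by two benzyloxy groups.

Step 14
Reactants: 21 3,5-bis(benzyloxy)-2-iodophenol
Product: 22 3,5-bis(benzyloxy)-2-iodophenyl trifluoromethanesulfonate
Conditions: Tf2O, pyridine, CH2Cl2, 0 °C
Reagents that add atoms: trifluoromethanesulfonic anhydride, O=S(=O)(OS(=O)(=O)C(F)(F)F)C(F)(F)F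
Why: O-Triflation of the phenol gives a 2-iodoaryl triflate, a precursor that releases an aryne at low temperature on iodine–magnesium exchange.

Step 15
Reactants: 19 (5S,6S)-5,6-dimethoxy-5,6-dimethyl-1,4-dioxan-2-one; 15 (2R,3S)-7-(benzyloxy)-2-[4-(benzyloxy)-3-methoxyphenyl]-3-({[tert-butyl(dimethyl)silyl]oxy}methyl)-2,3-dihydro-1-benzofuran-4-carbaldehyde; 22 3,5-bis(benzyloxy)-2-iodophenyl trifluoromethanesulfonate
Product: 28 (2R,3R)-5,7-bis(benzyloxy)-2-[(2R,3S)-7-(benzyloxy)-2-[4-(benzyloxy)-3-methoxyphenyl]-3-({[tert-butyl(dimethyl)silyl]oxy}methyl)-2,3-dihydro-1-benzofuran-4-yl]-3-{[(2S)-2-methoxy-3-oxobutan-2-yl]oxy}-2,3-dihydro-4H-chromen-4-one, via lithium enolate 23 (not isolated), via lithium aldolate 24 (not isolated), via aryne 25 (not isolated), via aryllithium ether 26 (not isolated), via hemiketal alkoxide 27 (not isolated)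
Conditions: 19, LiN(SiMe3)2, THF, −78 °C; add 15, −78 °C; then 22 (2 equiv), Me3SiCH2MgCl (2 equiv), −78 to −40 °C; AcOH, −78 °C
Reagents that add atoms: none
Why: Proposed new method: the lithium enolate 23 of the glycolate lactone adds to aldehyde 15 (C2–C3); the lithium aldolate 24 then adds through O1 to benzyne 25, released from 22 by iodine–magnesium exchange at −78 °C, at the aryne carbon remote from the neighbouring benzyloxy group (O1–C8a); the aryllithium 26 formed at C4a attacks the lactone carbonyl (C4–C4a) and expels the ketal oxygen, whose hemiketal alkoxide 27 loses methoxide to leave ketone 28 with O3 masked as a mixed ketal. The closest known reactions are the anti-selective lithium enolate aldol of this butanediacetal glycolate with aldehydes, the generation of arynes from 2-iodoaryl triflates with a silylmethyl Grignard reagent, and the annulation of arynes with salicylate esters to xanthones (oxygen nucleophile adds to the aryne, the aryl anion acylates intramolecularly); new is their union in one flask on an aliphatic aldolate. Ring C is closed by 6-exo-trig attack of the C4a carbanion on the lactone carbonyl, after the two intermolecular bond formations. C3 is set by attack on the enolate face anti to the axial 5-methoxy group of the locked chair, and C2 by the closed chair transition state of the ring-constrained enolate with the aryl group equatorial, which gives the anti aldol and hence the trans (2R,3R) chromanone; neither centre is touched again in this step. The step needs attack of O1 at C8a and not at C4a, which the 3-benzyloxy group of the aryne secures by directing nucleophiles to the distal carbon and stabilising the adjacent anion (ring A is symmetric, so only one aryne can form). It also needs the aldolate to persist, which should follow from the poor leaving ability of a lactone enolate at −78 °C, and acylation of 26 before protonation, which the six-membered geometry and the absence of any acid stronger than HN(SiMe3)2 should favour.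

Step 16
Reactants: 28 (2R,3R)-5,7-bis(benzyloxy)-2-[(2R,3S)-7-(benzyloxy)-2-[4-(benzyloxy)-3-methoxyphenyl]-3-({[tert-butyl(dimethyl)silyl]oxy}methyl)-2,3-dihydro-1-benzofuran-4-yl]-3-{[(2S)-2-methoxy-3-oxobutan-2-yl]oxy}-2,3-dihydro-4H-chromen-4-one
Product: 29 (2R,3R)-5,7-bis(benzyloxy)-2-[(2R,3S)-7-(benzyloxy)-2-[4-(benzyloxy)-3-methoxyphenyl]-3-(hydroxymethyl)-2,3-dihydro-1-benzofuran-4-yl]-3-hydroxy-2,3-dihydro-4H-chromen-4-one
Conditions: 1 M aq. HCl, THF, rt
Reagents that add atoms: none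
Why: Acid hydrolysis of the acyclic mixed ketal on O3 and of the primary silyl ether should proceed under conditions that leave benzyl ethers, the trans-dihydrobenzofuran and the 2,3-trans chromanone (the stable epimer at C3) unchanged.

Step 17
Reactants: 29 (2R,3R)-5,7-bis(benzyloxy)-2-[(2R,3S)-7-(benzyloxy)-2-[4-(benzyloxy)-3-methoxyphenyl]-3-(hydroxymethyl)-2,3-dihydro-1-benzofuran-4-yl]-3-hydroxy-2,3-dihydro-4H-chromen-4-one
Product: 30 (2R,3R)-3,5,7-trihydroxy-2-[(2R,3S)-7-hydroxy-2-(4-hydroxy-3-methoxyphenyl)-3-(hydroxymethyl)-2,3-dihydro-1-benzofuran-4-yl]-2,3-dihydro-4H-chromen-4-one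
Conditions: H2 (1 atm), Pd/C, EtOAc/MeOH, rt
Reagents that add atoms: none
Why: Catalytic hydrogenolysis of the four phenolic benzyl ethers is fast under neutral conditions, the standard last step for benzyl-protected flavanonols, and no stereocentre is affected.

**Compound list**

1 | 4-(benzyloxy)-3-methoxybenzaldehyde | COc1cc(C=O)ccc1OCc1ccccc1 | starting material
2 | 1-(benzyloxy)-4-(2,2-dibromoethenyl)-2-methoxybenzene | COc1cc(C=C(Br)Br)ccc1OCc1ccccc1 | intermediate
3 | lithium [4-(benzyloxy)-3-methoxyphenyl]ethynide | [Li]C#Cc1ccc(OCc2ccccc2)c(OC)c1 | intermediate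
4 | methyl 3-[4-(benzyloxy)-3-methoxyphenyl]prop-2-ynoate | COC(=O)C#Cc1ccc(OCc2ccccc2)c(OC)c1 | intermediate
5 | 4-(benzyloxy)-3-hydroxybenzaldehyde | O=Cc1ccc(OCc2ccccc2)c(O)c1 | starting material
6 | methyl (2Z)-3-[2-(benzyloxy)-5-formylphenoxy]-3-[4-(benzyloxy)-3-methoxyphenyl]prop-2-enoate | COC(=O)/C=C(\Oc1cc(C=O)ccc1OCc1ccccc1)c1ccc(OCc2ccccc2)c(OC)c1 | intermediate
7 | (S)-1-aminoindane | N[C@H]1CCc2ccccc12 | starting material
8 | (E)-N-[(1S)-indan-1-yl] aldimine of 6 | COC(=O)/C=C(\Oc1cc(/C=N/[C@H]2CCc3ccccc23)ccc1OCc1ccccc1)c1ccc(OCc2ccccc2)c(OC)c1 | intermediate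
9 | (E)-N-[(1S)-indan-1-yl] aldimine of 10 (2,3-cis-dihydrobenzofuran) | COc1cc([C@@H]2Oc3c(OCc4ccccc4)ccc(/C=N/[C@H]4CCc5ccccc45)c3[C@@H]2C(=O)OC)ccc1OCc1ccccc1 | intermediate
10 | methyl (2R,3S)-7-(benzyloxy)-2-[4-(benzyloxy)-3-methoxyphenyl]-4-formyl-2,3-dihydro-1-benzofuran-3-carboxylate (cis) | COc1cc([C@@H]2Oc3c(OCc4ccccc4)ccc(C=O)c3[C@@H]2C(=O)OC)ccc1OCc1ccccc1 | intermediate
11 | methyl (2R,3R)-7-(benzyloxy)-2-[4-(benzyloxy)-3-methoxyphenyl]-4-formyl-2,3-dihydro-1-benzofuran-3-carboxylate (trans) | COc1cc([C@@H]2Oc3c(OCc4ccccc4)ccc(C=O)c3[C@H]2C(=O)OC)ccc1OCc1ccccc1 | intermediate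
12 | methyl (2R,3R)-7-(benzyloxy)-2-[4-(benzyloxy)-3-methoxyphenyl]-4-(dimethoxymethyl)-2,3-dihydro-1-benzofuran-3-carboxylate | COc1cc([C@@H]2Oc3c(OCc4ccccc4)ccc(C(OC)OC)c3[C@H]2C(=O)OC)ccc1OCc1ccccc1 | intermediate
13 | [(2R,3S)-7-(benzyloxy)-2-[4-(benzyloxy)-3-methoxyphenyl]-4-(dimethoxymethyl)-2,3-dihydro-1-benzofuran-3-yl]methanol | COc1cc([C@@H]2Oc3c(OCc4ccccc4)ccc(C(OC)OC)c3[C@H]2CO)ccc1OCc1ccccc1 | intermediate
14 | tert-butyl{[(2R,3S)-7-(benzyloxy)-2-[4-(benzyloxy)-3-methoxyphenyl]-4-(dimethoxymethyl)-2,3-dihydro-1-benzofuran-3-yl]methoxy}dimethylsilane | COc1cc([C@@H]2Oc3c(OCc4ccccc4)ccc(C(OC)OC)c3[C@H]2CO[Si](C)(C)C(C)(C)C)ccc1OCc1ccccc1 | intermediate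
15 | (2R,3S)-7-(benzyloxy)-2-[4-(benzyloxy)-3-methoxyphenyl]-3-({[tert-butyl(dimethyl)silyl]oxy}methyl)-2,3-dihydro-1-benzofuran-4-carbaldehyde | COc1cc([C@@H]2Oc3c(OCc4ccccc4)ccc(C=O)c3[C@H]2CO[Si](C)(C)C(C)(C)C)ccc1OCc1ccccc1 | intermediate
16 | (S)-3-chloropropane-1,2-diol | OC[C@H](O)CCl | starting material
17 | (2S,3S,5S)-5-(chloromethyl)-2,3-dimethoxy-2,3-dimethyl-1,4-dioxane | ClC[C@@H]1CO[C@](C)(OC)[C@@](C)(OC)O1 | intermediate
18 | (2S,3S)-2,3-dimethoxy-2,3-dimethyl-5-methylidene-1,4-dioxane | C=C1CO[C@](C)(OC)[C@@](C)(OC)O1 | intermediate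
19 | (5S,6S)-5,6-dimethoxy-5,6-dimethyl-1,4-dioxan-2-one | O=C1CO[C@](C)(OC)[C@@](C)(OC)O1 | intermediate
20 | 3,5-bis(benzyloxy)phenol | Oc1cc(OCc2ccccc2)cc(OCc2ccccc2)c1 | starting material
21 | 3,5-bis(benzyloxy)-2-iodophenol | Oc1cc(OCc2ccccc2)cc(OCc2ccccc2)c1I | intermediate
22 | 3,5-bis(benzyloxy)-2-iodophenyl trifluoromethanesulfonate | O=S(=O)(Oc1cc(OCc2ccccc2)cc(OCc2ccccc2)c1I)C(F)(F)F | intermediate
23 | lithium enolate of 19 | [Li+].[O-]C1=CO[C@](C)(OC)[C@@](C)(OC)O1 | intermediate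
24 | lithium (R)-alkoxide of the anti aldol: (3R,5S,6S)-3-[(R)-aryl(oxido)methyl]-5,6-dimethoxy-5,6-dimethyl-1,4-dioxan-2-one, aryl = benzofuran-4-yl of 15 | [Li+].COc1cc([C@@H]2Oc3c(OCc4ccccc4)ccc([C@@H]([O-])[C@H]4O[C@](C)(OC)[C@@](C)(OC)OC4=O)c3[C@H]2CO[Si](C)(C)C(C)(C)C)ccc1OCc1ccccc1 | intermediate
25 | 3,5-bis(benzyloxy)benzyne (1,2-didehydro) | C1#CC(OCc2ccccc2)=CC(OCc2ccccc2)=C1 | intermediate
26 | 2-lithio-3,5-bis(benzyloxy)phenyl ether of the aldol 24 | COc1cc([C@@H]2Oc3c(OCc4ccccc4)ccc([C@@H](Oc4cc(OCc5ccccc5)cc(OCc5ccccc5)c4[Li])[C@H]4O[C@](C)(OC)[C@@](C)(OC)OC4=O)c3[C@H]2CO[Si](C)(C)C(C)(C)C)ccc1OCc1ccccc1 | intermediate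
27 | lithium hemiketal alkoxide: chromanone of 28 with O3 bearing (2S,3R)-2,3-dimethoxy-3-oxidobutan-2-yl | [Li+].COc1cc([C@@H]2Oc3c(OCc4ccccc4)ccc([C@H]4Oc5cc(OCc6ccccc6)cc(OCc6ccccc6)c5C(=O)[C@@H]4O[C@](C)(OC)[C@@](C)(OC)[O-])c3[C@H]2CO[Si](C)(C)C(C)(C)C)ccc1OCc1ccccc1 | intermediate
28 | (2R,3R)-5,7-bis(benzyloxy)-2-[(2R,3S)-7-(benzyloxy)-2-[4-(benzyloxy)-3-methoxyphenyl]-3-({[tert-butyl(dimethyl)silyl]oxy}methyl)-2,3-dihydro-1-benzofuran-4-yl]-3-{[(2S)-2-methoxy-3-oxobutan-2-yl]oxy}-2,3-dihydro-4H-chromen-4-one | COc1cc([C@@H]2Oc3c(OCc4ccccc4)ccc([C@H]4Oc5cc(OCc6ccccc6)cc(OCc6ccccc6)c5C(=O)[C@@H]4O[C@](C)(OC)C(C)=O)c3[C@H]2CO[Si](C)(C)C(C)(C)C)ccc1OCc1ccccc1 | intermediate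
29 | (2R,3R)-5,7-bis(benzyloxy)-2-[(2R,3S)-7-(benzyloxy)-2-[4-(benzyloxy)-3-methoxyphenyl]-3-(hydroxymethyl)-2,3-dihydro-1-benzofuran-4-yl]-3-hydroxy-2,3-dihydro-4H-chromen-4-one | COc1cc([C@@H]2Oc3c(OCc4ccccc4)ccc([C@H]4Oc5cc(OCc6ccccc6)cc(OCc6ccccc6)c5C(=O)[C@@H]4O)c3[C@H]2CO)ccc1OCc1ccccc1 | intermediate
30 | (2R,3R)-3,5,7-trihydroxy-2-[(2R,3S)-7-hydroxy-2-(4-hydroxy-3-methoxyphenyl)-3-(hydroxymethyl)-2,3-dihydro-1-benzofuran-4-yl]-2,3-dihydro-4H-chromen-4-one | COc1cc([C@@H]2Oc3c(O)ccc([C@H]4Oc5cc(O)cc(O)c5C(=O)[C@@H]4O)c3[C@H]2CO)ccc1O | target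

**Step count and risks**

Total step count: 17. Longest linear sequence: 12 steps (steps 1–9, then 15–17).

Steps most likely to fail:

1. Step 15 (proposed new method). The aryl anion 26 may be protonated, by hexamethyldisilazane or by internal transfer of the acidic C3 hydrogen, before it acylates. The aldolate may also lose the aryne to competing nucleophiles, or revert by retro-aldol while the aryne is being generated. Fallback by known chemistry, setting out from 15: commercial 1-[2,4-bis(benzyloxy)-6-hydroxyphenyl]ethanone is protected (MOMCl, i-Pr2NEt, CH2Cl2) as 1-[2,4-bis(benzyloxy)-6-(methoxymethoxy)phenyl]ethan-1-one F1. Claisen–Schmidt condensation of F1 with 15 (KOH, EtOH/THF, rt) gives the (E)-chalcone F2. Juliá–Colonna epoxidation (poly-L-leucine, urea–H2O2, DBU, THF) gives the (αR,βS)-epoxy ketone F3. HCl in MeOH/THF removes the methoxymethyl and silyl groups, and the freed phenol opens the epoxide at the benzylic carbon with inversion, giving the trans-flavanonol 29, where the route is rejoined before step 17.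

2. Step 4. The facial selectivity imposed by the N-indanyl imine on the hydroarylation may be insufficient, so that the benzofuran is carried forward in low enantiomeric purity. Fallback, setting out from 12: the ester is saponified (LiOH, THF/H2O) to (2R,3R)-7-(benzyloxy)-2-[4-(benzyloxy)-3-methoxyphenyl]-4-(dimethoxymethyl)-2,3-dihydro-1-benzofuran-3-carboxylic acid F4, which is resolved by crystallisation of its 1-phenylethylammonium salt F5, formed with whichever enantiomer of the amine brings the (2R,3R) acid out of solution. The salt is partitioned between ethyl acetate and cold aqueous NaH2PO4 and the acid re-esterified (MeI, K2CO3, DMF), returning to 12 as a single enantiomer.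

3. Step 13. Iodination may occur at the carbon between the two benzyloxy groups, or twice. Fallback, setting out from 20: the phenol is converted (ClC(O)NEt2, K2CO3, MeCN) into 3,5-bis(benzyloxy)phenyl diethylcarbamate F6. Directed ortho-lithiation (s-BuLi, TMEDA, THF, −78 °C) and quenching with I2 gives 3,5-bis(benzyloxy)-2-iodophenyl diethylcarbamate F7, the carbamate fixing the site. Cleavage with KOH in EtOH at reflux returns 21.

**Further compounds**

F1 | step 15 | 1-[2,4-bis(benzyloxy)-6-(methoxymethoxy)phenyl]ethan-1-one | CC(=O)c1c(OCOC)cc(OCc2ccccc2)cc1OCc1ccccc1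
F2 | step 15 | (2E)-3-[(2R,3S)-7-(benzyloxy)-2-[4-(benzyloxy)-3-methoxyphenyl]-3-({[tert-butyl(dimethyl)silyl]oxy}methyl)-2,3-dihydro-1-benzofuran-4-yl]-1-[2,4-bis(benzyloxy)-6-(methoxymethoxy)phenyl]prop-2-en-1-one | COc1cc([C@@H]2Oc3c(OCc4ccccc4)ccc(/C=C/C(=O)c4c(OCOC)cc(OCc5ccccc5)cc4OCc4ccccc4)c3[C@H]2CO[Si](C)(C)C(C)(C)C)ccc1OCc1ccccc1
F3 | step 15 | [(2R,3S)-3-{(2R,3S)-7-(benzyloxy)-2-[4-(benzyloxy)-3-methoxyphenyl]-3-({[tert-butyl(dimethyl)silyl]oxy}methyl)-2,3-dihydro-1-benzofuran-4-yl}oxiran-2-yl][2,4-bis(benzyloxy)-6-(methoxymethoxy)phenyl]methanone | COc1cc([C@@H]2Oc3c(OCc4ccccc4)ccc([C@@H]4O[C@H]4C(=O)c4c(OCOC)cc(OCc5ccccc5)cc4OCc4ccccc4)c3[C@H]2CO[Si](C)(C)C(C)(C)C)ccc1OCc1ccccc1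
F4 | step 4 | (2R,3R)-7-(benzyloxy)-2-[4-(benzyloxy)-3-methoxyphenyl]-4-(dimethoxymethyl)-2,3-dihydro-1-benzofuran-3-carboxylic acid | COc1cc([C@@H]2Oc3c(OCc4ccccc4)ccc(C(OC)OC)c3[C@H]2C(O)=O)ccc1OCc1ccccc1
F5 | step 4 | 1-phenylethylammonium salt of F4 (the structure does not show the hand of the enantiopure amine) | COc1cc([C@@H]2Oc3c(OCc4ccccc4)ccc(C(OC)OC)c3[C@H]2C([O-])=O)ccc1OCc1ccccc1.CC([NH3+])c1ccccc1
F6 | step 13 | 3,5-bis(benzyloxy)phenyl diethylcarbamate | CCN(CC)C(=O)Oc1cc(OCc2ccccc2)cc(OCc2ccccc2)c1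
F7 | step 13 | 3,5-bis(benzyloxy)-2-iodophenyl diethylcarbamate | CCN(CC)C(=O)Oc1cc(OCc2ccccc2)cc(OCc2ccccc2)c1I
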